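In the alder run first end groups fell fast and then slowly: 56.5% of the charge remained at 15.0 min, where links read highest, although second end groups went in at 0.95 equiv. So I count 0.458 first end groups gone per second end group charged. This is an apparent figure and no count of second end groups coupled, because the first end groups gone include 4.6% in side product A beside 32.0% in links, and 6.90% of the charge stands in no reading.

| setting | alder | cedar | oak | larch | south-east | west | south-west |
|---|---|---|---|---|---|---|---|
| first end groups | 20 mM | 10 mM | 15 mM | 20 mM | 20 mM | 20 mM (fed, over 2.0 h) | 20 mM |
| second end groups | 0.95 equiv | 0.95 equiv | 0.95 equiv | 1.9 equiv | 0.950 equiv | 0.950 equiv | 0.950 equiv (fed, over 2.0 h) |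
| remark | run made earlier | run made earlier | run made earlier | run made earlier | everything together at the start | all else is in the flask from the start; the feed brings no volume worth counting | all else is in the flask from the start; the feed brings no volume worth counting |
| time |  |  |  |  | 3.0 h | 3.0 h | 3.0 h |

- alder (time / min: links / %, side product A / %, first end groups / %): 8.00: 29.2, 1.2, 65.4; 15.0: 32.0, 4.6, 56.5; 30.0: 29.2, 9.0, 49.3; 60.0: 24.7, 15.3, 37.1; 120: 19.8, 21.7, 24.8
- cedar (time / h: links / %, side product A / %, first end groups / %): 0.667: 20.3, 4.9, 66.6; 1.33: 17.0, 10.2, 59.3; 2.00: 15.7, 12.1, 53.7; 2.50: 13.9, 13.9, 50.9; 3.00: 12.3, 15.4, 47.9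
- oak (time / h: links / %, side product A / %, first end groups / %): 0.250: 26.7, 3.5, 65.1; 0.833: 23.6, 11.0, 50.1; 1.33: 21.4, 13.6, 45.0; 2.00: 17.0, 18.3, 37.5; 3.00: 14.0, 21.7, 31.2
- larch (time / h: links / %, side product A / %, first end groups / %): 0.250: 54.4, 5.6, 31.7; 0.417: 53.9, 8.5, 24.6; 0.833: 51.1, 14.3, 16.2; 1.50: 46.9, 17.6, 8.1; 3.00: 43.7, 23.0, 3.3

(standard deviation of a reading: 0.5 percentage points)



- which flask leads in share of links in links plus side product A ("all alike" within 1.5 percentage points) (south-east / west / south-west / all alike)
- share of links in links plus side product A at the end, south-east
- share of links in links plus side product A at the end, west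
- share of links in links plus side product A at the end, south-west

Call the capture number, an apparent selectivity factor, that figure divided by one minus that figure: 0.845 for alder. I assume that the number scales with the concentration of first end groups, and that first end groups gone per second end group charged are the number over one plus the number.

For the oak run this gives 0.633, so 63.2% of first end groups left, against 65.1% read at 0.250 h. For the larch run the same number gives 13.0%, but the reading is 31.7%, so one number fails once first end groups are drawn down during capture.

In west the feed has delivered 0.125 of the charge by 15.0 min, so I scale the number to 0.106, which leaves 90.9% of first end groups. Links in alder fall while first end groups remain, and west keeps more of those than alder's 24.8% at 120 min, so I put the share in west under the other two.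

The forecast named west as leader, with 39%, 48% and 36% for south-east, west and south-west, on the ground that “feeding the first ends keeps them scarce while links build”.

The flasks give 39.2%, 21.2% and 42.8% for south-east, west and south-west, so south-west leads.

    first end groups + second end groups ⇌ links + released group (K = 190, k = 0.0870 /M/s)
    first end groups + released group → side product A (k = 0.0170 /M/s)
    second end groups → decomposed reagent (k = 0.00220 /s)
    first end groups + links → side product B (k = 0.0110 /M/s)

West's capture number of 0.106 gave 90.9%, and west holds 90.6% of its first end groups at 3.00 h. There, nearly all of the second end groups became decomposed reagent, 18.3 mM of 19.0 mM charged. The neighbouring flask, west at 5.0 mM of first end groups, scales to a capture number of 0.0264, which reckons 97.6% left, and it holds 98.1% at 3.00 h.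

(The data come from a simulation on assumed constants; noise was put on by code.)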